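## Retrosynthetic overview
1. Plicatic acid 16 ⇒ spiro[4.5]decadienone 15. In the forward direction a dienone–phenol 1,2-shift moves C1 from C4a to C8a, expands the cyclopentane to ring B and unmasks the ring A phenol.
2. 15 ⇒ 12. While ring A is a dienone, ring C is the only phenol, so it can be ortho-oxygenated selectively. The C3=CH2 group is the latent C3(OH)CH2OH.
3. 12 ⇒ 10. The C4–C4a bond comes from dearomatising para-alkylation of one of two identical guaiacyl groups by the allylic CH2–O of a β-methylene lactone.
4. 10 ⇒ 8 ⇒ 5 + tetronic acid 6, by methylenation, asymmetric C2 hydroxylation and oxidative C1–C2 coupling. Tetronic acid supplies COOH, C2, C3 and C4. Then 5 ⇒ 2 × guaiacol + CH2O, and guaiacol ⇒ catechol.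
5. Ring order: rings A and C (from catechol) → sacrificial lactone (from 6) → spiro cyclopentane (step 6) → ring B by expansion (step 9).

Assumption: the SMILES is read as (1S,2S,3R), natural (−)-plicatic acid; the tetralin locants C1–C4, C4a and C8a are used for the same atoms in all intermediates; 12–15 are carried as both epimers at the spiro carbon, which is erased in step 9.

## Route

Step 1
Reactants: 1 catechol
Product: 2 guaiacol (2-methoxyphenol)
Conditions: MeI (1.0 equiv), K2CO3, acetone, reflux; distil
Reagents that add atoms: iodomethane, CI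
Why: Williamson O-methylation (SN2) of the catechol monoanion, in which limiting MeI keeps dimethylation low; no stereocentre is formed.

Step 2
Reactants: 2 guaiacol (2 equiv, used in excess); 3 formaldehyde
Product: 5 4,4′-methylenebis(2-methoxyphenol), via vanillyl alcohol 4 (not isolated)
Conditions: 37% aq CH2O (0.5 equiv), H2SO4 (cat.), neat 2, 70 °C; crystallise the p,p′-isomer
Reagents that add atoms: none
Why: Acid-catalysed hydroxyalkylation followed by Friedel–Crafts condensation (bisphenol synthesis), in which the free OH directs both C–C bonds para and excess 2 suppresses oligomers; no stereocentre is formed.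

Step 3
Reactants: 5 4,4′-methylenebis(2-methoxyphenol); 6 tetronic acid (4-hydroxyfuran-2(5H)-one)
Product: 8 3-[bis(4-hydroxy-3-methoxyphenyl)methyl]-4-hydroxyfuran-2(5H)-one, via quinone methide 7 (not isolated)
Conditions: DDQ (1.0 equiv, slow addition), 6 (1.5 equiv), MeCN, 0 °C → rt
Reagents that add atoms: none
Why: Cross-dehydrogenative coupling, in which DDQ abstracts hydride from the doubly benzylic CH2 to give p-quinone methide 7 and the soft C3 carbon of the vinylogous acid 6 adds 1,6 with rearomatisation; the more hindered, electron-poorer C1–H of 8 is not re-oxidised, and C1 carries two identical aryl groups so it is not yet a stereocentre.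

Step 4
Reactants: 8 3-[bis(4-hydroxy-3-methoxyphenyl)methyl]-4-hydroxyfuran-2(5H)-one
Product: 9 (3S)-3-[bis(4-hydroxy-3-methoxyphenyl)methyl]-3-hydroxyfuran-2,4(3H,5H)-dione
Conditions: 3-phenyl-2-(phenylsulfonyl)oxaziridine (1.2 equiv), N-(9-anthracenylmethyl)cinchonidinium chloride (10 mol %; the cinchoninium analogue gives the antipode), K2HPO4 (0.2 equiv), THF–toluene, −20 °C
Reagents that add atoms: 3-phenyl-2-(phenylsulfonyl)oxaziridine, O=S(=O)(N1OC1c1ccccc1)c1ccccc1
Why: Catalytic asymmetric electrophilic α-hydroxylation of a β-dicarbonyl (Davis oxygen transfer under chiral ion-pair control), in which only the acidic tetronic acid is ionised, the chiral ammonium cation shields one face of the planar tetronate so that oxygen is delivered to give (S)-C2, and the un-ionised phenols are inert to the oxaziridine.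

Step 5
Reactants: 9 (3S)-3-[bis(4-hydroxy-3-methoxyphenyl)methyl]-3-hydroxyfuran-2,4(3H,5H)-dione
Product: 10 (3S)-3-[bis(4-hydroxy-3-methoxyphenyl)methyl]-3-hydroxy-4-methylideneoxolan-2-one
Conditions: CH2Br2/Zn/TiCl4 (pre-formed reagent, 6 equiv), THF–CH2Cl2, 0 °C → rt; then H2O
Reagents that add atoms: dibromomethane, BrCBr
Why: Lombardo methylenation, in which the non-basic gem-dimetallic titanium methylidene reagent olefinates the easily enolised ketone in preference to the lactone and avoids the base that would trigger retro-1,6-addition of 9; the OH groups are only metalated (hence the excess) and are freed on work-up, and C2 is untouched.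

Step 6
Reactants: 10 (3S)-3-[bis(4-hydroxy-3-methoxyphenyl)methyl]-3-hydroxy-4-methylideneoxolan-2-one
Product: 12 (1S,2S)-2-hydroxy-1-(4-hydroxy-3-methoxyphenyl)-7-methoxy-3-methylidene-8-oxospiro[4.5]deca-6,9-diene-2-carboxylic acid (both epimers at spiro C5), via allylic iodide acid 11 (not isolated)
Conditions: LiI (2 equiv), LiOC(CH3)3 (1.1 equiv), DMF (0.01 M), 70 °C; then cold 1 M HCl to pH 3
Reagents that add atoms: none
Why: Proposed new method: iodide-relay dearomative spirocyclisation – the phenolate para carbon cannot displace the lactone carboxylate directly (the leaving oxygen is held syn to the tether so no backside trajectory exists, and SN2′ attack on the methylene would be 5-endo), but iodide opens the allylic alkyl–oxygen bond (SN2 or SN2′ give the same 2-substituted allyl iodide 11), the freed CH2I rotates anti to the nucleophile and is attacked 5-exo-tet by the para carbon (C4a) of one of the two diastereotopic phenolates, returning iodide, while re-lactonisation of 11 is reversible and harmless; the aryl group that reacts is the one leaving the spectator aryl trans to the carboxylate on the forming cyclopentane, which sets C1 as (S); the closest known reaction types are the Winstein–Masamune Ar1-5 phenolate para-alkylation, LiI alkyl–oxygen cleavage of esters, and halide-relay catalysis as in epoxide/CO2 coupling.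

Step 7
Reactants: 12 spirodienone acid
Product: 13 (1S,2S,3R)-2,3-dihydroxy-3-(hydroxymethyl)-1-(4-hydroxy-3-methoxyphenyl)-7-methoxy-8-oxospiro[4.5]deca-6,9-diene-2-carboxylic acid
Conditions: OsO4 (2 mol %), NMO (1.3 equiv), acetone–H2O, 0 °C → rt
Reagents that add atoms: N-methylmorpholine N-oxide, C[N+]1([O-])CCOCC1; water, O
Why: Catalytic OsO4/NMO syn-dihydroxylation, in which the 1,1-disubstituted alkene reacts faster than the electron-poor dienone C=C bonds and OsO4 approaches anti to the allylic C2–OH (Kishi's rule) and anti to the cis-1,3 aryl group, placing C3–OH trans to C2–OH, that is (3R).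

Step 8
Reactants: 13 spirodienone triol acid
Product: 15 (1S,2S,3R)-1-(3,4-dihydroxy-5-methoxyphenyl)-2,3-dihydroxy-3-(hydroxymethyl)-7-methoxy-8-oxospiro[4.5]deca-6,9-diene-2-carboxylic acid, via ortho-quinone 14 (not isolated)
Conditions: (KSO3)2NO (2.2 equiv), KH2PO4 buffer (pH 6), H2O–acetone, 0 °C; then aq Na2S2O4
Reagents that add atoms: potassium nitrosodisulfonate, [K+].[K+].[O]N(S(=O)(=O)[O-])S(=O)(=O)[O-]
Why: Teuber oxidation, in which ring C is the only phenol left (ring A is masked as the dienone) and its para position is blocked, so the nitrosodisulfonate radical oxygenates the free ortho carbon to o-quinone 14, which dithionite reduces at once to the catechol; the stereocentres are untouched.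

Step 9
Reactants: 15 spirodienone catechol acid
Product: 16 (−)-plicatic acid, (1S,2S,3R)-1-(3,4-dihydroxy-5-methoxyphenyl)-2,3,7-trihydroxy-3-(hydroxymethyl)-6-methoxy-1,2,3,4-tetrahydronaphthalene-2-carboxylic acid
Conditions: CF3CO2H (10 vol %), H2O–MeCN, 25 °C
Reagents that add atoms: none
Why: Acid-catalysed dienone–phenol rearrangement (cationic 1,2-shift, ring expansion), in which O-protonation of the cross-conjugated dienone makes C8a electrophilic, the doubly activated benzylic C1 (a far better migrating group than primary C4) shifts from spiro C4a to C8a (the CH para to OMe, not the hindered CH next to OMe), and loss of H+ rearomatises ring A so the cyclopentane becomes six-membered ring B with C4 para to OH; C1 migrates with retention, and if it ionises to the ring C quinone methide instead, re-closure through the chair with aryl, CO2H and CH2OH all equatorial gives the same (1S) centre, while C2 and C3 are not touched.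

## Compound list
1 | catechol | Oc1ccccc1O | starting material
2 | guaiacol | COc1ccccc1O | intermediate
3 | formaldehyde | C=O | starting material
4 | vanillyl alcohol | COc1cc(CO)ccc1O | intermediate
5 | 4,4′-methylenebis(2-methoxyphenol) | COc1cc(Cc2ccc(O)c(OC)c2)ccc1O | intermediate
6 | tetronic acid | O=C1C=C(O)CO1 | starting material
7 | 4-(4-hydroxy-3-methoxybenzylidene)-2-methoxycyclohexa-2,5-dien-1-one | COC1=CC(=Cc2ccc(O)c(OC)c2)C=CC1=O | intermediate
8 | 3-[bis(4-hydroxy-3-methoxyphenyl)methyl]-4-hydroxyfuran-2(5H)-one | COc1cc(ccc1O)C(c1ccc(O)c(OC)c1)C1=C(O)COC1=O | intermediate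
9 | (3S)-3-[bis(4-hydroxy-3-methoxyphenyl)methyl]-3-hydroxyfuran-2,4(3H,5H)-dione | COc1cc(ccc1O)C(c1ccc(O)c(OC)c1)[C@@]1(O)C(=O)OCC1=O | intermediate
10 | (3S)-3-[bis(4-hydroxy-3-methoxyphenyl)methyl]-3-hydroxy-4-methylideneoxolan-2-one | COc1cc(ccc1O)C(c1ccc(O)c(OC)c1)[C@@]1(O)C(=O)OCC1=C | intermediate
11 | (2S)-2-[bis(4-hydroxy-3-methoxyphenyl)methyl]-2-hydroxy-3-(iodomethyl)but-3-enoic acid | COc1cc(ccc1O)C(c1ccc(O)c(OC)c1)[C@@](O)(C(=O)O)C(=C)CI | intermediate
12 | (1S,2S)-spirodienone acid with C3=CH2 (spiro carbon unassigned) | COC1=CC2(C=CC1=O)CC(=C)[C@](O)(C(=O)O)[C@H]2c1ccc(O)c(OC)c1 | intermediate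
13 | (1S,2S,3R)-spirodienone triol acid | COC1=CC2(C=CC1=O)C[C@@](O)(CO)[C@](O)(C(=O)O)[C@H]2c1ccc(O)c(OC)c1 | intermediate
14 | (1S,2S,3R)-spirodienone triol acid with ring C as 5-methoxy-3,4-dioxocyclohexa-1,5-dienyl | COC1=CC2(C=CC1=O)C[C@@](O)(CO)[C@](O)(C(=O)O)[C@H]2C1=CC(=O)C(=O)C(OC)=C1 | intermediate
15 | (1S,2S,3R)-spirodienone triol acid with ring C as 3,4-dihydroxy-5-methoxyphenyl | COC1=CC2(C=CC1=O)C[C@@](O)(CO)[C@](O)(C(=O)O)[C@H]2c1cc(O)c(O)c(OC)c1 | intermediate
16 | (−)-plicatic acid | COc1cc2c(cc1O)[C@H](c1cc(O)c(O)c(OC)c1)[C@@](O)(C(=O)O)[C@](O)(CO)C2 | target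

## Step count and risks
Total step count: 9. Longest linear sequence: 9 (1 → 16).

**Step 6 (the new step).** The stationary concentration of 11 may be too low, intermolecular O-alkylation may compete, and the choice between the two aryl groups may be poor. The fallback uses known chemistry only, sets out from 10 and comes back at 12. Me3SiBr in CH2Cl2 cleaves the allylic alkyl–oxygen bond of the lactone, and aqueous work-up gives the allylic bromide acid F1. Me3SiCHN2 in toluene–MeOH esterifies only the carboxylic acid, giving the bromo methyl ester F2, which can no longer close back through a carboxylate. A classical Winstein–Masamune cyclisation (KOC(CH3)3, t-BuOH–THF, high dilution) then gives the spirodienone methyl ester F3. LiOH saponification with a cold, mildly acidic work-up returns 12.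

**Step 4.** The tetronate is a weak, non-chelating nucleophile, so both rate and enantioselectivity may be low. The fallback replaces asymmetric catalysis by classical resolution, sets out from 8 and comes back at 12.
- The same oxaziridine with catalytic Et3N gives the racemic hydroxy dione F4.
- The step 5 conditions give the racemic methylene lactone F5.
- The step 6 conditions give, through the racemic allylic iodide acid F6 formed in the flask, the racemic spirodienone acid F7.
- Crystallisation with the 1-phenylethylamine enantiomer that precipitates the (1S,2S)-acid gives the less soluble diastereomeric ammonium salt F8. One trial crystallisation settles the choice.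
- Cold acidification to pH 3 releases 12.

**Step 7.** OsO4 may attack the wrong face of the exocyclic alkene or the methoxy-enone. The fallback inverts the stereochemical logic, sets out from 12 and comes back at 16. Hydroxyl-directed (Henbest) epoxidation with mCPBA, syn to C2–OH, gives the spiro-epoxide acid F9. Treatment with (KSO3)2NO and then ascorbic acid converts ring C, through the quinone epoxide F10, into the catechol epoxide F11. Aqueous CF3CO2H opens the epoxide at tertiary C3 with inversion, giving 15 in the flask, and triggers the ring expansion in the same operation to give 16.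

## Further compounds
F1 | step 6 | (2S)-2-[bis(4-hydroxy-3-methoxyphenyl)methyl]-3-(bromomethyl)-2-hydroxybut-3-enoic acid | COc1cc(ccc1O)C(c1ccc(O)c(OC)c1)[C@@](O)(C(=O)O)C(=C)CBr
F2 | step 6 | methyl (2S)-2-[bis(4-hydroxy-3-methoxyphenyl)methyl]-3-(bromomethyl)-2-hydroxybut-3-enoate | COc1cc(ccc1O)C(c1ccc(O)c(OC)c1)[C@@](O)(C(=O)OC)C(=C)CBr
F3 | step 6 | methyl ester of 12 | COC1=CC2(C=CC1=O)CC(=C)[C@](O)(C(=O)OC)[C@H]2c1ccc(O)c(OC)c1
F4 | step 4 | rac-9 | COc1cc(ccc1O)C(c1ccc(O)c(OC)c1)C1(O)C(=O)OCC1=O
F5 | step 4 | rac-10 | COc1cc(ccc1O)C(c1ccc(O)c(OC)c1)C1(O)C(=O)OCC1=C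
F6 | step 4 | rac-11 | COc1cc(ccc1O)C(c1ccc(O)c(OC)c1)C(O)(C(=O)O)C(=C)CI
F7 | step 4 | rac-12 (1:1 pair of enantiomers) | COC1=CC2(C=CC1=O)CC(=C)[C@](O)(C(=O)O)[C@H]2c1ccc(O)c(OC)c1.COC1=CC2(C=CC1=O)CC(=C)[C@@](O)(C(=O)O)[C@@H]2c1ccc(O)c(OC)c1
F8 | step 4 | 1-phenylethylammonium salt of 12 (amine stereochemistry not shown) | COC1=CC2(C=CC1=O)CC(=C)[C@](O)(C(=O)[O-])[C@H]2c1ccc(O)c(OC)c1.CC([NH3+])c1ccccc1
F9 | step 7 | spiro-epoxide of 12, epoxide oxygen cis to C2–OH (C3 S) | COC1=CC2(C=CC1=O)C[C@]3(CO3)[C@](O)(C(=O)O)[C@H]2c1ccc(O)c(OC)c1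
F10 | step 7 | ring C ortho-quinone of F9 | COC1=CC2(C=CC1=O)C[C@]3(CO3)[C@](O)(C(=O)O)[C@H]2C1=CC(=O)C(=O)C(OC)=C1
F11 | step 7 | ring C catechol of F9 | COC1=CC2(C=CC1=O)C[C@]3(CO3)[C@](O)(C(=O)O)[C@H]2c1cc(O)c(O)c(OC)c1
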